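**Assumption:** natural (+)-catechin (2R,3S, commercial) is accepted as a starting material; it supplies both stereocentres, which no later step touches.

## Retrosynthetic overview

1. Pilosanol B ⇒ remove four O-benzyl groups and one O-TBS group from a protected 8-(arylmethyl)-(+)-catechin.
2. Key disconnection, C8–CH2 bond ⇒ flavan-8-ylboronic acid + acylphloroglucinol Mannich base (an o-quinone methide precursor), joined by a proposed boron-relay deaminative arylation.
3. Boronic acid ⇐ 8-bromo-tetra-O-benzylcatechin ⇐ (+)-catechin; the C8-selective bromination settles C8 versus C6.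
4. Mannich base ⇐ 4,6-dihydroxy-2-methoxy-3-methyl-isobutyrophenone ⇐ 2-methylphloroglucinol + isobutyryl chloride (acylation, OH differentiation, O-methylation).
5. Ring order: no ring is built. The chroman and catechol rings come intact from catechin and the phloroglucinol ring from 2-methylphloroglucinol; they are substituted, joined, then deprotected.

## Route

**Step 1**
Reactants: 1, (+)-catechin [(2R,3S)-2-(3,4-dihydroxyphenyl)chromane-3,5,7-triol]
Product: 2, (2R,3S)-5,7-bis(benzyloxy)-2-[3,4-bis(benzyloxy)phenyl]chroman-3-ol
Conditions: BnBr (4.4 equiv), K2CO3, DMF, 0 °C → rt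
Reagents that add atoms: benzyl bromide, BrCc1ccccc1
Why: Williamson etherification; K2CO3 ionises only the four phenols, so the secondary 3-OH stays free, and the mild conditions do not epimerise C2 or C3.

**Step 2**
Reactants: 2
Product: 3, (2R,3S)-5,7-bis(benzyloxy)-2-[3,4-bis(benzyloxy)phenyl]-8-bromochroman-3-ol
Conditions: NBS (1.0 equiv), CH2Cl2, −78 °C → rt
Reagents that add atoms: N-bromosuccinimide, O=C1CCC(=O)N1Br
Why: Electrophilic aromatic bromination; in the tetrabenzyl ether C8 (between OBn and the ring oxygen) is much more accessible than C6 (between two OBn), which is well-established selectivity for this substrate.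

**Step 3**
Reactants: 3
Product: 4, tert-butyl{[(2R,3S)-5,7-bis(benzyloxy)-2-[3,4-bis(benzyloxy)phenyl]-8-bromochroman-3-yl]oxy}dimethylsilane
Conditions: TBSCl, imidazole, DMF, rt
Reagents that add atoms: tert-butyldimethylsilyl chloride, CC(C)(C)[Si](C)(C)Cl
Why: Imidazole-promoted silylation masks the only acidic proton before organolithium chemistry; the stereocentres are not involved.

**Step 4**
Reactants: 4
Product: 5, [(2R,3S)-5,7-bis(benzyloxy)-2-[3,4-bis(benzyloxy)phenyl]-3-[(tert-butyldimethylsilyl)oxy]chroman-8-yl]boronic acid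
Conditions: n-BuLi (1.1 equiv), THF, −78 °C; B(OiPr)3, −78 → 0 °C; aq. NH4Cl
Reagents that add atoms: triisopropyl borate, CC(C)OB(OC(C)C)OC(C)C; water, O
Why: Bromine–lithium exchange at −78 °C outruns any deprotonation, and borate trapping then hydrolysis gives the boronic acid, so boron sits exactly where bromine was (C8).

**Step 5**
Reactants: 6, 2-methylbenzene-1,3,5-triol (2-methylphloroglucinol); 7, isobutyryl chloride
Product: 8, 1-(2,4,6-trihydroxy-3-methylphenyl)-2-methylpropan-1-one
Conditions: AlCl3 (4 equiv), PhNO2, 65 °C; ice/HCl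
Reagents that add atoms: isobutyryl chloride (7), CC(C)C(Cl)=O
Why: Friedel–Crafts acylation; the two free ring positions of 6 are equivalent by symmetry, so only one mono-ketone can form, and the first acyl group deactivates the ring toward a second.

**Step 6**
Reactants: 8
Product: 9, 1-[4,6-bis(benzyloxy)-2-hydroxy-3-methylphenyl]-2-methylpropan-1-one
Conditions: BnBr (2.05 equiv), K2CO3, DMF, 0 °C → rt; chromatography
Reagents that add atoms: benzyl bromide, BrCc1ccccc1
Why: Williamson etherification under weak base alkylates the most acidic para-OH and then the less hindered ortho-OH, leaving free the carbonyl-chelated OH that is flanked by the C-methyl group.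

**Step 7**
Reactants: 9
Product: 10, 1-[4,6-bis(benzyloxy)-2-methoxy-3-methylphenyl]-2-methylpropan-1-one
Conditions: MeI (excess), Cs2CO3, DMF, 40 °C
Reagents that add atoms: iodomethane, CI
Why: Williamson O-methylation of the one remaining (chelated) phenol under forcing conditions; no other nucleophilic site is present.

**Step 8**
Reactants: 10
Product: 11, 1-(4,6-dihydroxy-2-methoxy-3-methylphenyl)-2-methylpropan-1-one
Conditions: H2 (1 atm), 10% Pd/C, EtOAc, rt
Reagents that add atoms: none
Why: Catalytic hydrogenolysis cleaves the two aryl benzyl ethers; the di-ortho-substituted aryl ketone is not reduced at 1 atm and rt.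

**Step 9**
Reactants: 11; 12, Eschenmoser's salt (N,N-dimethylmethyleneiminium iodide)
Product: 13, 1-{3-[(dimethylamino)methyl]-2,4-dihydroxy-6-methoxy-5-methylphenyl}-2-methylpropan-1-one
Conditions: 12 (1.05 equiv), CH2Cl2/MeCN, 0 °C → rt; aq. NaHCO3
Reagents that add atoms: Eschenmoser's salt (12), C=[N+](C)C.[I-]
Why: Mannich aminomethylation; the only unsubstituted ring carbon lies between two OH groups and is strongly nucleophilic, so the future bridging CH2 is installed at the single possible site.

**Step 10 (key step, new)**
Reactants: 5 (1.3 equiv); 13 (1.0 equiv)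
Product: 14, 1-[3-({(2R,3S)-5,7-bis(benzyloxy)-2-[3,4-bis(benzyloxy)phenyl]-3-[(tert-butyldimethylsilyl)oxy]chroman-8-yl}methyl)-2,4-dihydroxy-6-methoxy-5-methylphenyl]-2-methylpropan-1-one
Conditions: 4 Å MS, toluene, rt → 60 °C, N2; aq. NH4Cl work-up
Reagents that add atoms: none (all product atoms come from 5 and 13)
Why: Proposed new method: boron-relay deaminative arylation of a phenolic Mannich base — the phenol of 13 esterifies the boronic acid and the NMe2 group coordinates boron (six-membered N→B chelate, tetracoordinate "ate" boron), C–N heterolysis then releases the acyl-o-quinone methide still O-bound to the aminoborate, and the electron-rich flavanyl group migrates from boron to the exocyclic CH2 through a six-membered transition state, so the C–C bond forms only at the boron-bearing carbon (C8) under neutral conditions that leave Bn, TBS and both stereocentres untouched and create no new stereocentre; the closest known reaction types are the Petasis borono-Mannich reaction and the addition of aryl boronates to o-quinone methides, neither shown for acylphloroglucinol Mannich bases or flavan-8-yl boron reagents.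

**Step 11**
Reactants: 14
Product: 15, 1-[3-({(2R,3S)-5,7-bis(benzyloxy)-2-[3,4-bis(benzyloxy)phenyl]-3-hydroxychroman-8-yl}methyl)-2,4-dihydroxy-6-methoxy-5-methylphenyl]-2-methylpropan-1-one
Conditions: TBAF, AcOH (1:1), THF, 0 °C → rt
Reagents that add atoms: none
Why: Fluoride-mediated desilylation, buffered with AcOH so the acidic acylphloroglucinol and the methylene bridge are not exposed to strong base; C3 keeps its configuration because only the O–Si bond breaks.

**Step 12**
Reactants: 15
Product: 16, pilosanol B, 1-[3-({(2R,3S)-2-(3,4-dihydroxyphenyl)-3,5,7-trihydroxychroman-8-yl}methyl)-2,4-dihydroxy-6-methoxy-5-methylphenyl]-2-methylpropan-1-one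
Conditions: H2 (1 atm), 20% Pd(OH)2/C, THF/MeOH, rt; filter under Ar
Reagents that add atoms: none
Why: Catalytic hydrogenolysis removes the four aryl benzyl ethers under neutral conditions that spare the hindered chelated ketone, the diarylmethane bridge and the C2/C3 stereocentres.

## Compound list

1 | (+)-catechin | c1c(O)cc(O)c2c1O[C@H](c1ccc(O)c(O)c1)[C@@H](O)C2 | starting material
2 | 5,7,3′,4′-tetra-O-benzyl-(+)-catechin | c1c(OCc2ccccc2)cc(OCc2ccccc2)c2c1O[C@H](c1ccc(OCc3ccccc3)c(OCc3ccccc3)c1)[C@@H](O)C2 | intermediate
3 | 8-bromo-5,7,3′,4′-tetra-O-benzyl-(+)-catechin | Brc1c(OCc2ccccc2)cc(OCc2ccccc2)c2c1O[C@H](c1ccc(OCc3ccccc3)c(OCc3ccccc3)c1)[C@@H](O)C2 | intermediate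
4 | 8-bromo-3-O-TBS-5,7,3′,4′-tetra-O-benzyl-(+)-catechin | Brc1c(OCc2ccccc2)cc(OCc2ccccc2)c2c1O[C@H](c1ccc(OCc3ccccc3)c(OCc3ccccc3)c1)[C@@H](O[Si](C)(C)C(C)(C)C)C2 | intermediate
5 | 3-O-TBS-5,7,3′,4′-tetra-O-benzyl-(+)-catechin-8-ylboronic acid | OB(O)c1c(OCc2ccccc2)cc(OCc2ccccc2)c2c1O[C@H](c1ccc(OCc3ccccc3)c(OCc3ccccc3)c1)[C@@H](O[Si](C)(C)C(C)(C)C)C2 | intermediate
6 | 2-methylbenzene-1,3,5-triol (2-methylphloroglucinol) | Cc1c(O)cc(O)cc1O | starting material
7 | isobutyryl chloride | CC(C)C(Cl)=O | starting material
8 | 1-(2,4,6-trihydroxy-3-methylphenyl)-2-methylpropan-1-one | CC(C)C(=O)c1c(O)cc(O)c(C)c1O | intermediate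
9 | 1-[4,6-bis(benzyloxy)-2-hydroxy-3-methylphenyl]-2-methylpropan-1-one | CC(C)C(=O)c1c(OCc2ccccc2)cc(OCc2ccccc2)c(C)c1O | intermediate
10 | 1-[4,6-bis(benzyloxy)-2-methoxy-3-methylphenyl]-2-methylpropan-1-one | CC(C)C(=O)c1c(OCc2ccccc2)cc(OCc2ccccc2)c(C)c1OC | intermediate
11 | 1-(4,6-dihydroxy-2-methoxy-3-methylphenyl)-2-methylpropan-1-one | CC(C)C(=O)c1c(O)cc(O)c(C)c1OC | intermediate
12 | Eschenmoser's salt (N,N-dimethylmethyleneiminium iodide) | C=[N+](C)C.[I-] | starting material
13 | 1-{3-[(dimethylamino)methyl]-2,4-dihydroxy-6-methoxy-5-methylphenyl}-2-methylpropan-1-one | CC(C)C(=O)c1c(O)c(CN(C)C)c(O)c(C)c1OC | intermediate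
14 | 3-O-TBS-5,7,3′,4′-tetra-O-benzyl-pilosanol B | COc1c(C)c(O)c(Cc2c(OCc3ccccc3)cc(OCc3ccccc3)c3c2O[C@H](c2ccc(OCc4ccccc4)c(OCc4ccccc4)c2)[C@@H](O[Si](C)(C)C(C)(C)C)C3)c(O)c1C(=O)C(C)C | intermediate
15 | 5,7,3′,4′-tetra-O-benzyl-pilosanol B | COc1c(C)c(O)c(Cc2c(OCc3ccccc3)cc(OCc3ccccc3)c3c2O[C@H](c2ccc(OCc4ccccc4)c(OCc4ccccc4)c2)[C@@H](O)C3)c(O)c1C(=O)C(C)C | intermediate
16 | pilosanol B | COc1c(C)c(O)c(Cc2c(O)cc(O)c3c2O[C@H](c2ccc(O)c(O)c2)[C@@H](O)C3)c(O)c1C(=O)C(C)C | target

## Summary

**Total step count:** 12

**Longest linear sequence:** 8 steps (Steps 5–12, from 2-methylphloroglucinol); the catechin branch is 7 steps (Steps 1–4, 10–12).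

**Three steps most likely to fail**

1. **Step 10 (proposed new coupling).** Risks are protodeboronation of the hindered, electron-rich boronic acid and self-condensation of the o-quinone methide. Fallback with known chemistry and inverted polarity: treat 4 with n-BuLi then DMF to give the 8-carbaldehyde, reduce with NaBH4 to the 8-hydroxymethyl flavan, and use it as the electrophile in an acid-catalysed Friedel–Crafts benzylation (cat. TsOH or BF3·OEt2, CH2Cl2) of phenol 11, whose only free ring carbon is the required one. This gives 14 directly, followed by Steps 11–12.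

2. **Step 6 (which ortho-OH is benzylated).** The selectivity rests on sterics and is expected, not guaranteed; the minor regioisomer would need to be separated and the assignment confirmed by NOE. Fallback: benzylate all three OH groups of 8, then remove one benzyl by chelation-controlled cleavage (BCl3, 1 equiv, or MgBr2·OEt2, CH2Cl2, −78 °C). This targets an ether ortho to the carbonyl and should prefer the one twisted by the neighbouring methyl, reaching 9 through deprotection selectivity instead of protection selectivity.

3. **Step 4 (aryllithium borylation and isolation of a 2,6-dialkoxyarylboronic acid).** Fallback: Pd-catalysed Miyaura borylation of bromide 3 (B2pin2, Pd(OAc)2/SPhos, KOAc, dioxane) to the chromatography-stable pinacol boronate. This avoids the organolithium and the free boronic acid, makes the TBS protection and removal (Steps 3 and 11) unnecessary, and the ester is used directly in Step 10.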